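**Retrosynthetic overview**
1. The oxetane is opened at its C(Me)–O bond, not at the acetal carbon, and the neighbouring C–Br goes with it. This retro 4-exo bromoetherification leads to a spiro-lactol that carries a 1-bromo-1,3-diene.
2. The spiro-lactol comes from the planar trienolate of 5-bromosafranal and (S)-2-isopropenyloxirane in an anionic formal [3+2]: C–C bond first, then O–C(acetal). Both oxygen rings are made in one flask.
3. 5-Bromosafranal comes from safranal by bromination of its only ring CH2. The carbocycle with its gem-dimethyl group is bought.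
4. The (S)-epoxide comes from the racemic epoxide by hydrolytic kinetic resolution. The racemate comes from methacrolein and a sulfonium methylide.
5. Ring order: cyclohexadiene (purchased), then tetrahydrofuran (as lactol), then oxetane.

Locants used below: C1 spiro carbon, C2 C(Me)–O, C3 CHBr, C4 =CH, C5 =CBr, C6 CMe2, C7 acetal CH, C8 CH2, C9 CH–isopropenyl. The target is 9R, 1S, 7S, 2S, 3S.
Assumption: alkylation of the planar trienolate by the chiral epoxide shows no useful facial bias at C1 (about 1:1), so the C1 epimer is removed by chromatography.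

Step 1
Reactants: 1 methacrolein
Product: 2 rac-2-(prop-1-en-2-yl)oxirane
Conditions: Me3SI, NaH, DMSO/THF, 0 °C to rt; distil
Reagents that add atoms: trimethylsulfonium iodide, C[S+](C)C.[I-]
Why: Corey–Chaykovsky epoxidation, in which the unstabilised sulfonium methylide adds 1,2 to the enal carbonyl and closes to the vinyl oxirane; the new stereocentre is racemic here and is resolved in step 2.

Step 2
Reactants: 2 rac-2-(prop-1-en-2-yl)oxirane
Product: 3 (S)-2-(prop-1-en-2-yl)oxirane
Conditions: (S,S)-N,N'-bis(3,5-di-tert-butylsalicylidene)cyclohexane-1,2-diaminatocobalt acetate, (salen)Co(OAc), trivalent cobalt, 0.5 mol %; H2O (0.55 equiv), neat, 0 °C to rt; distil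
Reagents that add atoms: none
Why: Jacobsen hydrolytic kinetic resolution, in which the (S,S)-catalyst (the one that leaves (S)-propylene oxide) hydrates (R)-2 and leaves (S)-3 in high ee; this carbon becomes C9 of the target.

Step 3
Reactants: 4 safranal
Product: 5 rac-5-bromo-2,6,6-trimethylcyclohexa-1,3-diene-1-carbaldehyde (5-bromosafranal)
Conditions: NBS (1.05 equiv), AIBN (5 mol %), PhCF3, 80 °C
Reagents that add atoms: N-bromosuccinimide, O=C1CCC(=O)N1Br
Why: Wohl–Ziegler bromination, in which abstraction of the only ring CH2 hydrogen (C5–H) gives a linearly conjugated pentadienyl radical extended by the formyl group and bromine transfer at C5 keeps the dienal conjugated; the C5 stereocentre is racemic and is erased in step 4.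

Step 4
Reactants: 5 rac-5-bromosafranal, 3 (S)-2-(prop-1-en-2-yl)oxirane
Product: 9 target CNP0141320.1, via potassium trienolate 6 (not isolated), via potassium lactolate 7 (not isolated), via spiro-lactol 8 (not isolated)
Conditions: KH (1.05 equiv), DME, 0 °C; 3 (1.5 equiv), DMPU, 0 to 40 °C; then CH2Cl2, AcOH (1.05 equiv), −78 °C; NBS (1.05 equiv), −78 to −20 °C, dark; chromatography
Reagents that add atoms: N-bromosuccinimide, O=C1CCC(=O)N1Br
Why: Proposed new method: KH removes the acidified C5–H of 5 to give the planar bromo-trienolate 6, which like other extended aldehyde enolates alkylates at the α-carbon C1 (deconjugative α-alkylation) by SN2 opening of the unhindered CH2 terminus of 3 (C9 is untouched and is R in the product), the released alkoxide closes 5-exo on the now non-enolisable C7 aldehyde to lactolate 7, and after protonation the equilibrating lactol 8 traps the bromonium ion of the most electron-rich alkene C2=C3 at the tertiary carbon C2 from the face that carries C7 (4-exo-trig, anti addition, so O and Br are trans, the oxetane is cis-fused, C7, C2 and C3 all follow from C1, and the isopropenyl group sits on the convex face), whereas C1 itself forms without useful bias and its epimer is removed by chromatography; the closest known reaction types are the enolate–epoxide route to γ-lactols, the KH-mediated C-alkylation of α-branched aldehyde enolates and the 4-exo bromolactonisation of cyclohexadienecarboxylic acids to bromo-β-lactones.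

**Compound list**
1 | methacrolein (2-methylprop-2-enal) | C=C(C)C=O | starting material
2 | rac-2-(prop-1-en-2-yl)oxirane | C=C(C)C1CO1 | intermediate
3 | (S)-2-(prop-1-en-2-yl)oxirane | C=C(C)[C@H]1CO1 | intermediate
4 | safranal (2,6,6-trimethylcyclohexa-1,3-diene-1-carbaldehyde) | CC1=C(C=O)C(C)(C)CC=C1 | starting material
5 | rac-5-bromo-2,6,6-trimethylcyclohexa-1,3-diene-1-carbaldehyde | CC1=C(C=O)C(C)(C)C(Br)C=C1 | intermediate
6 | potassium (3-bromo-2,2,6-trimethylcyclohexa-3,5-dien-1-ylidene)methanolate | [K+].[O-]C=C1C(C)=CC=C(Br)C1(C)C | intermediate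
7 | potassium (3R,5R)-9-bromo-6,10,10-trimethyl-3-(prop-1-en-2-yl)-2-oxaspiro[4.5]deca-6,8-dien-1-olate (anomers) | C=C(C)[C@H]1C[C@@]2(C([O-])O1)C(C)=CC=C(Br)C2(C)C.[K+] | intermediate
8 | (3R,5R)-9-bromo-6,10,10-trimethyl-3-(prop-1-en-2-yl)-2-oxaspiro[4.5]deca-6,8-dien-1-ol (anomers; same spatial arrangement at the spiro carbon as in 9, the descriptor changes with the ranking) | C=C(C)[C@H]1C[C@@]2(C(O)O1)C(C)=CC=C(Br)C2(C)C | intermediate
9 | CNP0141320.1, tricyclic dibromo oxetane acetal (9R,1S,7S,2S,3S in the locants above) | C=C(C)[C@H]1C[C@@]23[C@@H](O1)O[C@]2(C)[C@@H](Br)C=C(Br)C3(C)C | target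

Total step count: 4. Longest linear sequence: 3 (steps 1, 2, 4).

**Steps most likely to fail**

Step 4. Three things can go wrong. A hindered aldehyde enolate has to open an epoxide. C1 is not controlled. The 4-exo closure competes with bromonium formation at the isopropenyl group and with oxidation of the lactol.

The fallback sets out from 5 and comes back at 8.
- Condense 5 with tert-leucine tert-butyl ester (4 Å sieves, CH2Cl2; amine of the handedness that later delivers (3R,5R)-8) to the aldimine tert-butyl 2-{(E)-[(5-bromo-2,6,6-trimethylcyclohexa-1,3-dien-1-yl)methylidene]amino}-3,3-dimethylbutanoate F1.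
- LiN(iPr)2 (THF, −78 °C) gives a chelated lithio-aza-trienolate. This metalloenamine opens 3 at its CH2 far more readily than an aldehyde enolate.
- The tert-butyl group of the chelate blocks one face of C1. The sense of induction must be checked.
- The product is the hydroxy-imine tert-butyl 2-{(E)-[((1R)-3-bromo-1-[(2R)-2-hydroxy-3-methylbut-3-en-1-yl]-2,2,6-trimethylcyclohexa-3,5-dien-1-yl)methylidene]amino}-3,3-dimethylbutanoate F2.
- Aqueous citric acid hydrolyses it to lactol 8, which is purified and then closed to 9 with NBS in a flask of its own.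

Step 3. Radical bromination could give the C3 or CH2Br isomers, or attack the formyl C–H.

The fallback sets out from 4 and comes back at 5.
- Soft enolisation (TBSOTf, Et3N, CH2Cl2, 0 °C) gives the trienol silyl ether tert-butyl[(2,2,6-trimethylcyclohexa-3,5-dien-1-ylidene)methoxy]dimethylsilane F3.
- NBS (THF, −78 °C) then brominates ionically at the vinylogous terminus C5. This is the only site that restores the fully conjugated dienal.

Step 2. The epoxide is volatile, and the selectivity factor of an isopropenyl oxirane in the hydrolytic resolution is untested.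

The fallback sets out from 1 and comes back at 3, bypassing 2.
- ClCH2I and MeLi·LiBr (THF, −78 °C, cold AcOH quench) add chloromethyllithium to 1 and give rac-1-chloro-3-methylbut-3-en-2-ol F4.
- Candida antarctica lipase B with vinyl acetate acylates the (S)-enantiomer (Kazlauskas rule, CH2Cl as the medium group). This gives (S)-1-chloro-3-methylbut-3-en-2-yl acetate F5, which is separated from the (R)-alcohol.
- K2CO3 in MeOH cleaves the acetate and closes the epoxide without touching the stereocentre, giving 3.

**Further compounds**
F1 | step 4 | tert-butyl 2-{(E)-[(5-bromo-2,6,6-trimethylcyclohexa-1,3-dien-1-yl)methylidene]amino}-3,3-dimethylbutanoate (hand of the tert-leucine unit not drawn here or in F2) | CC1=C(/C=N/C(C(C)(C)C)C(=O)OC(C)(C)C)C(C)(C)C(Br)C=C1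
F2 | step 4 | tert-butyl 2-{(E)-[((1R)-3-bromo-1-[(2R)-2-hydroxy-3-methylbut-3-en-1-yl]-2,2,6-trimethylcyclohexa-3,5-dien-1-yl)methylidene]amino}-3,3-dimethylbutanoate | C=C(C)[C@H](O)C[C@@]1(/C=N/C(C(C)(C)C)C(=O)OC(C)(C)C)C(C)=CC=C(Br)C1(C)C
F3 | step 3 | tert-butyl[(2,2,6-trimethylcyclohexa-3,5-dien-1-ylidene)methoxy]dimethylsilane | CC1=CC=CC(C)(C)C1=CO[Si](C)(C)C(C)(C)C
F4 | step 2 | rac-1-chloro-3-methylbut-3-en-2-ol | C=C(C)C(O)CCl
F5 | step 2 | (S)-1-chloro-3-methylbut-3-en-2-yl acetate | C=C(C)[C@H](OC(C)=O)CCl
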